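## The problem

Compound 26 is a bicyclo[3.2.1]oct-3-en-8-one. The one-carbon bridge C8 is a ketone held between two fully substituted bridgeheads, C1 (methoxy) and C5 (allyl). The two-carbon bridge carries C6 (methyl, turned away from C8) and C7 (3,4-dimethoxyphenyl, on the C8 side), trans to each other. The three-carbon bridge carries the C2 acetate, also on the C8 side, next to the enol ether C3(OMe)=C4.

The five stereocentres (1S,2S,5S,6R,7S) are contiguous but not independent. A bridge can only span one face, so C1 follows from C5, and C5 can be derived from C6 in a small ring. C7 neighbours C6 but is more safely set by a catalyst. C2 is the only centre that must be made by attack on the finished bicycle, and the face open to a reagent there depends on what C8 carries at that moment.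

The enol ether with its allylic acetate will not survive aqueous acid. The terminal alkene rules out hydrogenation, ozonolysis and hydroboration once it is in place. The dimethoxyphenyl ring limits strong oxidants and Lewis acids, and every β-hydroxy ketone on the way can revert by retro-aldol cleavage.

The enabling feature is seen when C8 is taken out. Carbons C1–C7 then form a seven-membered ring in which C1 is α to the C2 carbonyl and lies across the ring from C5. With C8 as a formyl group on quaternary C5 and C3 already an enol-ether carbon, C1–H is the only acidic hydrogen, so C1–C8 is an aldol bond that can be closed across the ring without any regiochemical question.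

(Carbon labels C1–C8 are those of the bicycle and are kept for the same atoms in every intermediate.)

## Retrosynthesis

**26 back to 22 (no C–C bond cut).** The C8 ketone is written as a silyl-protected carbinol (25, 24) and the C2 acetate as an alcohol (23) that comes from the C2 ketone 22. With C8 as a ketone the open face of C2 is the C8 side, and hydride would give the wrong epimer. A C8 oxygen pointing over the C2–C4 bridge closes that face, as the syn-methyl group does in camphor. It should be a silyl ether and not a free hydroxyl, because a free hydroxyl could hand hydride to the very face it is meant to block, and because only one hydroxyl is then present at the acetylation. Asked of the forward steps: 1,2-reduction from the C6–C7 side, acetylation, desilylation, oxidation of a hindered carbinol.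

**22 back to 20 (cut C1–C8).** This is the transannular aldol. The neighbouring cuts (C4–C5, C5–C6, C6–C7) each keep one small ring and must create a quaternary bridgehead in or before the closure. The C1–C8 cut opens the five- and the six-membered ring at once and leaves the monocyclic keto aldehyde 20 with three stereocentres; C1 need not be controlled because it is enolised. The forward reaction must enolise only at C1 and must hold the aldolate; silylation in the same flask does the second and delivers 22 directly.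

**20 back to 17 (cut C3=C4).** The aldehyde of 20 comes from the primary alcohol 19 and its silyl ether 18; the ring of 18 is opened at the enol-ether double bond to the keto phosphonate aldehyde 17. A metathesis at the same bond would have to tell the C5 vinyl group from the C5 allyl group. Cuts at C1–C2 or C2–C3 would need acyl-anion chemistry. An intramolecular Horner–Wadsworth–Emmons reaction has one nucleophilic carbon under mild base (C3, not C1), gives the ring alkene cis by necessity and brings the C3 methoxy group with the phosphonate. It requires that the two one-carbon arms on C5 differ: C4 an aldehyde, C8 a silyl-protected alcohol.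

**17 back to 14 and 15 (cut C2–C3).** The aldehyde of 17 is stored as the dithiane of 16, and 16 is the acylation product of the lithiated phosphonate 15 with the α-methoxy ester 14. The precursor is an open chain with the three stereocentres C5, C6, C7.

**14 back to 10 and 11 (cut C1–O and C7–aryl).** The C1 methoxy group comes from oxidation of the ester enolate of 12 (13, then 14), with no stereochemical demand. The aryl group comes from conjugate addition of boronic acid 11 to the (E)-enoate 10 under a chiral rhodium catalyst. Catalyst control is preferred here because the bias of the C6 centre in an open chain cannot be relied on.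

**10 back to 6 (cut C7=C1).** The enoate is the Wittig product of aldehyde 9, which comes from alcohol 8, the dithioacetal-opened form of lactol 7, itself the half-reduced lactone 6. The lactone carbonyl carbon thus becomes C4 and the lactone CH2–O carbon becomes C7.

**6 back to 2 and 3 (cut C5–C8 and C5–allyl).** Both bonds are made by enolate alkylation of the (S)-β-methyl lactone 2, through 4 and 5. In a five-membered lactone an electrophile enters anti to the β-substituent. C8 must end up trans to the C6 methyl group (the methyl is on the face away from the C8 bridge), so allyl bromide 3 is introduced first and the one-carbon electrophile second. This order is the whole stereochemical argument for C5.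

**2 back to 1.** The lactone is the hydrogenation product of butenolide 1; this step sets C6, the centre from which the others are derived.

## Roads not taken

**Alternative 1:** the cut is C6–C7, with the five-membered ring made first. A cross-conjugated dienone A2 would be closed by a Lewis-acid-promoted conrotatory 4π cyclisation (Sc(OTf)3 with a chiral pybox ligand), and the oxyallyl cation would be quenched by Et3SiH to give cyclopentanone A1.
- Merits: one catalytic step makes the ring, the C6–C7 bond and the trans aryl/methyl pair. A2 is a short-chain dienone, so A1 would be reached in far fewer steps than the eight that the chosen route spends before 12.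
- Weak points: A1 is less than half of the target. Both α-carbons are only tertiary and unconfigured, and the three-carbon bridge C2–C3–C4 has to be annulated across them. This creates two quaternary bridgeheads one after the other on a crowded ketone that enolises on both sides, with the methoxy enone and C2 still to come. The enantioselective, hydride-interrupted variant of the cyclisation has a narrow substrate range.
- Comparison: Alternative 1 is clearly better for C6/C7. Against this the chosen plan sets the fact that after its ring-forming step only functional-group changes remain, whereas here the hardest bonds are still to be made.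

**Alternative 2:** the cut is C5–C6. The N-(acyloxy)phthalimide ester A4, built on a cyclohexenedione, would be reduced by photoexcited Ru(bpy)3Cl2 and an amine. The C6 radical formed on loss of CO2 would add 5-exo to C5 and give the bicyclic dione A3.
- Merits: a radical adds readily to a carbon that becomes quaternary, the conditions are neutral, and the C2 acetate is already in place. In tolerance of hindrance and functionality the closure is better than an enolate reaction on a keto aldehyde.
- Weak points: A4 must already contain the quaternary C1 ether with the right relation to C2 and to C7 in the side chain, so the bridgehead problem is moved and not solved. C6 is set by a planar radical under conformational control only. A3 carries a C3 ketone and a C4 methylene, so the enol ether needs a regioselective O-methylation in competition with enolisation toward the acetate-bearing C2.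
- Comparison: the chosen plan has a more demanding closing step but derives every centre from C6 through ring-controlled steps, and its enol ether is in place before the bicycle exists.

**Alternative 3:** the cut is C4–C5. Cyclopentanone A6, with a (bromoalkenyl) side chain on C1, would be closed by palladium-catalysed α-alkenylation of its C5 enolate (Pd2(dba)3, a bulky phosphine, K3PO4) to give A5.
- Merits: this closure type is well established for bridged ketones. It makes C5 quaternary in the ring-forming step, only C5 can enolise, and C2 arrives configured as a silyl ether. The end game would be two steps against four here. In closure and end game this road is at least as good as the chosen one.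
- Weak points: the burden lies in A6. C1 must be made quaternary together with the exocyclic C2 carbinol, two adjacent centres of which only the ring one has an obvious control element. A sensitive β-bromo enol ether has to be carried through that assembly.
- Comparison: the chosen plan has a longer end game, but C1 costs nothing in the key step and C2 comes from a reduction whose facial course is dictated by the bicycle itself.

Key step: step 16

## Route

Remark: the enantiomer of the BINAP complex that hydrogenates 1 to the (S)-lactone is assigned by a test reaction; the sense is checked on the sign of rotation of 2.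

Remark: C1 is carried as a mixture of epimers from 13 to 20 (and C3 in 16 and 17); all isomers converge in steps 13 and 16.

Step 1
Reactants: 1 4-methylfuran-2(5H)-one
Product: 2 (4S)-4-methyloxolan-2-one
Conditions: H2 (100 atm), Ru(OAc)2(BINAP) (0.5 mol%; ligand enantiomer chosen for (S)-2), CH2Cl2–MeOH, 50 °C
Reagents that add atoms: none
Why: Ru–BINAP hydrogenation of a β-substituted butenolide is an established enantioselective alkene hydrogenation; it sets C6, from which C5 and then C1 are derived.

Step 2
Reactants: 2 (4S)-4-methyloxolan-2-one; 3 allyl bromide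
Product: 4 (3S,4S)-4-methyl-3-(prop-2-en-1-yl)oxolan-2-one
Conditions: LiN(iPr)2, THF, −78 °C; then 3, −78 → −40 °C
Reagents that add atoms: none
Why: Lactone enolate alkylation; the electrophile enters the planar five-membered enolate anti to the C6 methyl group, giving the trans lactone (this C5 configuration is erased again in step 3).

Step 3
Reactants: 4 (3S,4S)-4-methyl-3-(prop-2-en-1-yl)oxolan-2-one
Product: 5 (3R,4S)-3-(hydroxymethyl)-4-methyl-3-(prop-2-en-1-yl)oxolan-2-one
Conditions: LiN(iPr)2, THF, −78 °C; then CH2O (gas, from cracked paraformaldehyde), −78 → −30 °C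
Reagents that add atoms: formaldehyde, C=O
Why: Aldol addition of the α-substituted lactone enolate to formaldehyde; attack again anti to the C6 methyl group puts the new carbon C8 trans and the allyl group cis to methyl, which is the C5 configuration of 26. The order of the two electrophiles decides this.

Step 4
Reactants: 5 (3R,4S)-3-(hydroxymethyl)-4-methyl-3-(prop-2-en-1-yl)oxolan-2-one
Product: 6 (3R,4S)-3-{[tert-butyl(diphenyl)silyl]oxymethyl}-4-methyl-3-(prop-2-en-1-yl)oxolan-2-one
Conditions: t-BuPh2SiCl, imidazole, DMF, rt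
Reagents that add atoms: tert-butyl(chloro)diphenylsilane, CC(C)(C)[Si](Cl)(c1ccccc1)c1ccccc1
Why: Silylation of a primary alcohol; the bulky silyl ether withstands the Lewis acid of step 6 and the bases that follow, and keeps C8 distinct from C4 until step 14.

Step 5
Reactants: 6 (3R,4S)-3-{[tert-butyl(diphenyl)silyl]oxymethyl}-4-methyl-3-(prop-2-en-1-yl)oxolan-2-one
Product: 7 (3R,4S)-3-{[tert-butyl(diphenyl)silyl]oxymethyl}-4-methyl-3-(prop-2-en-1-yl)oxolan-2-ol
Conditions: i-Bu2AlH, CH2Cl2, −78 °C
Reagents that add atoms: none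
Why: Half-reduction of a γ-lactone to the lactol through a tetrahedral aluminate that is stable at low temperature; C4 reaches the aldehyde level.

Step 6
Reactants: 7 (3R,4S)-3-{[tert-butyl(diphenyl)silyl]oxymethyl}-4-methyl-3-(prop-2-en-1-yl)oxolan-2-ol
Product: 8 (2S,3R)-3-{[tert-butyl(diphenyl)silyl]oxymethyl}-3-(1,3-dithian-2-yl)-2-methylhex-5-en-1-ol
Conditions: HS(CH2)3SH, BF3·OEt2, CH2Cl2, −30 → 0 °C
Reagents that add atoms: propane-1,3-dithiol, SCCCS
Why: Dithioacetalisation of a lactol opens the ring for good; C4 is stored as a dithiane and the C7 hydroxyl is set free for chain extension.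

Step 7
Reactants: 8 (2S,3R)-3-{[tert-butyl(diphenyl)silyl]oxymethyl}-3-(1,3-dithian-2-yl)-2-methylhex-5-en-1-ol
Product: 10 methyl (2E,4R,5R)-5-{[tert-butyl(diphenyl)silyl]oxymethyl}-5-(1,3-dithian-2-yl)-4-methylocta-2,7-dienoate, via aldehyde 9 (not isolated)
Conditions: SO3·pyridine, DMSO, i-Pr2NEt, CH2Cl2, 0 °C; then Ph3P=CHCO2Me, rt → 40 °C
Reagents that add atoms: methyl (triphenyl-λ5-phosphanylidene)acetate, COC(=O)C=P(c1ccccc1)(c1ccccc1)c1ccccc1
Why: Parikh–Doering oxidation leaves the thioacetal alone, and the Wittig reaction of the stabilised ylide in the same flask is E-selective; the α-methyl aldehyde is not isolated, which protects C6.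

Step 8
Reactants: 10 methyl (2E,4R,5R)-5-{[tert-butyl(diphenyl)silyl]oxymethyl}-5-(1,3-dithian-2-yl)-4-methylocta-2,7-dienoate; 11 (3,4-dimethoxyphenyl)boronic acid
Product: 12 methyl (3S,4R,5R)-5-{[tert-butyl(diphenyl)silyl]oxymethyl}-3-(3,4-dimethoxyphenyl)-5-(1,3-dithian-2-yl)-4-methyloct-7-enoate
Conditions: 11 (2.5 equiv), [Rh(OH)((S)-BINAP)]2 (3 mol%), dioxane–H2O (10:1), 50 °C
Reagents that add atoms: none
Why: Hayashi–Miyaura conjugate addition of an arylboronic acid to an (E)-enoate; with (S)-BINAP the aryl group should enter the α-si face, the sense established for this catalyst, which makes C7 (S) with aryl and methyl in the relation that becomes trans on the ring. Catalyst control is expected to override the bias of C6.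

Step 9
Reactants: 12 methyl (3S,4R,5R)-5-{[tert-butyl(diphenyl)silyl]oxymethyl}-3-(3,4-dimethoxyphenyl)-5-(1,3-dithian-2-yl)-4-methyloct-7-enoate
Product: 13 methyl (2RS,3S,4R,5R)-5-{[tert-butyl(diphenyl)silyl]oxymethyl}-3-(3,4-dimethoxyphenyl)-5-(1,3-dithian-2-yl)-2-hydroxy-4-methyloct-7-enoate
Conditions: KN(SiMe3)2, THF, −78 °C; then 2-(benzenesulfonyl)-3-phenyloxaziridine
Reagents that add atoms: 2-(benzenesulfonyl)-3-phenyloxaziridine, O=S(=O)(N1OC1c1ccccc1)c1ccccc1
Why: Davis oxidation of an ester enolate brings in the C1 oxygen; the configuration at C1 is of no consequence because C1 is enolised in step 16.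

Step 10
Reactants: 13 methyl (2RS,3S,4R,5R)-5-{[tert-butyl(diphenyl)silyl]oxymethyl}-3-(3,4-dimethoxyphenyl)-5-(1,3-dithian-2-yl)-2-hydroxy-4-methyloct-7-enoate
Product: 14 methyl (2RS,3S,4R,5R)-5-{[tert-butyl(diphenyl)silyl]oxymethyl}-3-(3,4-dimethoxyphenyl)-5-(1,3-dithian-2-yl)-2-methoxy-4-methyloct-7-enoate
Conditions: NaH, MeI, THF–DMF, 0 °C
Reagents that add atoms: iodomethane, CI
Why: Williamson methylation of the alkoxide, run cold and briefly without silver salts so that the dithiane sulfur atoms are not alkylated.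

Step 11
Reactants: 14 methyl (2RS,3S,4R,5R)-5-{[tert-butyl(diphenyl)silyl]oxymethyl}-3-(3,4-dimethoxyphenyl)-5-(1,3-dithian-2-yl)-2-methoxy-4-methyloct-7-enoate; 15 diethyl (methoxymethyl)phosphonate
Product: 16 diethyl [(1RS,3RS,4S,5R,6R)-6-{[tert-butyl(diphenyl)silyl]oxymethyl}-4-(3,4-dimethoxyphenyl)-6-(1,3-dithian-2-yl)-1,3-dimethoxy-5-methyl-2-oxonon-8-en-1-yl]phosphonate
Conditions: 15 (2.5 equiv), LiN(iPr)2, THF, −78 °C; then 14, −78 → −40 °C
Reagents that add atoms: none
Why: Acylation of a lithiated phosphonate by an ester (phosphonate Claisen condensation); the excess anion deprotonates the product and so shields the new ketone. C3 arrives with its methoxy group.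

Step 12
Reactants: 16 diethyl [(1RS,3RS,4S,5R,6R)-6-{[tert-butyl(diphenyl)silyl]oxymethyl}-4-(3,4-dimethoxyphenyl)-6-(1,3-dithian-2-yl)-1,3-dimethoxy-5-methyl-2-oxonon-8-en-1-yl]phosphonate
Product: 17 diethyl [(1RS,3RS,4S,5R,6R)-6-{[tert-butyl(diphenyl)silyl]oxymethyl}-4-(3,4-dimethoxyphenyl)-6-formyl-1,3-dimethoxy-5-methyl-2-oxonon-8-en-1-yl]phosphonate
Conditions: MeI, CaCO3, MeCN–H2O (9:1), 40 °C
Reagents that add atoms: water, O
Why: Alkylative hydrolysis of the dithiane under near-neutral conditions that spare the alkene, the silyl ether and the electron-rich arene; the C4 aldehyde is released on a carbon without α-hydrogen.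

Step 13
Reactants: 17 diethyl [(1RS,3RS,4S,5R,6R)-6-{[tert-butyl(diphenyl)silyl]oxymethyl}-4-(3,4-dimethoxyphenyl)-6-formyl-1,3-dimethoxy-5-methyl-2-oxonon-8-en-1-yl]phosphonate
Product: 18 (4S,5R,6S,7RS)-4-{[tert-butyl(diphenyl)silyl]oxymethyl}-6-(3,4-dimethoxyphenyl)-2,7-dimethoxy-5-methyl-4-(prop-2-en-1-yl)cyclohept-2-en-1-one
Conditions: LiCl, DBU, MeCN (0.005 M), rt → 45 °C
Reagents that add atoms: none
Why: Intramolecular Horner–Wadsworth–Emmons reaction under Masamune–Roush conditions; the mild base deprotonates only the phosphonate carbon, so C3 and not C1 attacks the non-enolisable C4 aldehyde. The ring alkene is cis by necessity and the methoxy enone arrives complete.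

Step 14
Reactants: 18 (4S,5R,6S,7RS)-4-{[tert-butyl(diphenyl)silyl]oxymethyl}-6-(3,4-dimethoxyphenyl)-2,7-dimethoxy-5-methyl-4-(prop-2-en-1-yl)cyclohept-2-en-1-one
Product: 19 (4S,5R,6S,7RS)-6-(3,4-dimethoxyphenyl)-4-(hydroxymethyl)-2,7-dimethoxy-5-methyl-4-(prop-2-en-1-yl)cyclohept-2-en-1-one
Conditions: Bu4NF, AcOH, THF, rt
Reagents that add atoms: none
Why: Fluoride cleavage of the silyl ether, buffered with acetic acid so that the enolisable α-methoxy ketone sees no strong base.

Step 15
Reactants: 19 (4S,5R,6S,7RS)-6-(3,4-dimethoxyphenyl)-4-(hydroxymethyl)-2,7-dimethoxy-5-methyl-4-(prop-2-en-1-yl)cyclohept-2-en-1-one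
Product: 20 (1S,2R,3S,4RS)-3-(3,4-dimethoxyphenyl)-4,6-dimethoxy-2-methyl-5-oxo-1-(prop-2-en-1-yl)cyclohept-6-ene-1-carbaldehyde
Conditions: Dess–Martin periodinane, NaHCO3, CH2Cl2, 0 °C → rt
Reagents that add atoms: none
Why: Buffered Dess–Martin oxidation of a neopentyl primary alcohol; the aldehyde has no α-hydrogen and is taken on at once.

Step 16
Reactants: 20 (1S,2R,3S,4RS)-3-(3,4-dimethoxyphenyl)-4,6-dimethoxy-2-methyl-5-oxo-1-(prop-2-en-1-yl)cyclohept-6-ene-1-carbaldehyde
Product: 22 (1R,5S,6R,7S,8R)-7-(3,4-dimethoxyphenyl)-1,3-dimethoxy-6-methyl-5-(prop-2-en-1-yl)-8-[(triethylsilyl)oxy]bicyclo[3.2.1]oct-3-en-2-one, via lithium aldolate 21 (not isolated)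
Conditions: LiN(SiMe3)2 (1.1 equiv), THF, −78 °C; then Et3SiOTf, −78 → −40 °C
Reagents that add atoms: triethylsilyl trifluoromethanesulfonate, CC[Si](CC)(CC)OS(=O)(=O)C(F)(F)F
Why: LiN(SiMe3)2 removes the C1 hydrogen, the only acidic one (C3 is an enol-ether carbon, the aldehyde sits on quaternary C5), and the lithium dienolate adds through C1 to the C8 aldehyde across the seven-membered ring; the closest known reaction type is the intramolecular aldol addition of a ketone enolate to a non-enolisable aldehyde three carbons away, which gives bridged 2-acylcyclopentanols. The cyclopentane C1–C7–C6–C5–C8 closes in a 5-(enolexo)-exo-trig mode and, by the same bond, the six-membered ring C1–C2–C3–C4–C5–C8 closes in a 6-(enolendo)-exo-trig mode. C1 becomes a stereocentre dictated by C5, because the one-carbon bridge can only reach the ring face on which the formyl group stands, so both C1 epimers of 20 converge. At C8, lithium bridges the enolate and aldehyde oxygens in a closed transition state and the aryl group on C7 crowds the alternative, so the C8 oxygen should end up over the C2–C4 bridge. No regioselectivity is asked for; what is needed is addition over its reversal, and Et3SiOTf secures this by silylating aldolate 21 at low temperature. Ketone 22 has no α-hydrogen left and is inert to the base, and its silyl ether is the group that steers step 17.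

Step 17
Reactants: 22 (1R,5S,6R,7S,8R)-7-(3,4-dimethoxyphenyl)-1,3-dimethoxy-6-methyl-5-(prop-2-en-1-yl)-8-[(triethylsilyl)oxy]bicyclo[3.2.1]oct-3-en-2-one
Product: 23 (1S,2S,5S,6R,7S,8R)-7-(3,4-dimethoxyphenyl)-1,3-dimethoxy-6-methyl-5-(prop-2-en-1-yl)-8-[(triethylsilyl)oxy]bicyclo[3.2.1]oct-3-en-2-ol
Conditions: NaBH4, CeCl3·7H2O, MeOH–THF, −40 °C
Reagents that add atoms: none
Why: Luche 1,2-reduction of the enone; the C8 silyloxy group lies over the C2–C4 bridge and closes the C8-side face of C2 (as the syn-methyl group does in camphor), so hydride should come from the side of the C6–C7 bridge and leave the C2 hydroxyl on the C8 side (2S). A silyl ether cannot deliver hydride internally.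

Step 18
Reactants: 23 (1S,2S,5S,6R,7S,8R)-7-(3,4-dimethoxyphenyl)-1,3-dimethoxy-6-methyl-5-(prop-2-en-1-yl)-8-[(triethylsilyl)oxy]bicyclo[3.2.1]oct-3-en-2-ol
Product: 24 (1S,2S,5S,6R,7S,8R)-7-(3,4-dimethoxyphenyl)-1,3-dimethoxy-6-methyl-5-(prop-2-en-1-yl)-8-[(triethylsilyl)oxy]bicyclo[3.2.1]oct-3-en-2-yl acetate
Conditions: Ac2O, pyridine, DMAP, CH2Cl2, rt
Reagents that add atoms: acetic anhydride, CC(=O)OC(C)=O
Why: DMAP-catalysed acetylation of the only free hydroxyl under basic conditions that the enol ether tolerates; no selectivity between two carbinols is needed.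

Step 19
Reactants: 24 (1S,2S,5S,6R,7S,8R)-7-(3,4-dimethoxyphenyl)-1,3-dimethoxy-6-methyl-5-(prop-2-en-1-yl)-8-[(triethylsilyl)oxy]bicyclo[3.2.1]oct-3-en-2-yl acetate
Product: 25 (1R,2S,5S,6R,7S,8R)-7-(3,4-dimethoxyphenyl)-8-hydroxy-1,3-dimethoxy-6-methyl-5-(prop-2-en-1-yl)bicyclo[3.2.1]oct-3-en-2-yl acetate
Conditions: HF·pyridine, pyridine, THF, 0 °C → rt
Reagents that add atoms: none
Why: Buffered fluoride cleavage of the triethylsilyl ether without water or base, so neither the enol ether nor the acetate is touched.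

Step 20
Reactants: 25 (1R,2S,5S,6R,7S,8R)-7-(3,4-dimethoxyphenyl)-8-hydroxy-1,3-dimethoxy-6-methyl-5-(prop-2-en-1-yl)bicyclo[3.2.1]oct-3-en-2-yl acetate
Product: 26 (1S,2S,5S,6R,7S)-7-(3,4-dimethoxyphenyl)-1,3-dimethoxy-6-methyl-8-oxo-5-(prop-2-en-1-yl)bicyclo[3.2.1]oct-3-en-2-yl acetate
Conditions: Dess–Martin periodinane, NaHCO3, CH2Cl2, rt
Reagents that add atoms: none
Why: Dess–Martin oxidation works on hindered secondary alcohols under buffered, non-aqueous conditions; the resulting ketone lies between two quaternary carbons, so neither epimerisation nor loss of acetate by elimination is possible.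

## Compound list

1 | 4-methylfuran-2(5H)-one | CC1=CC(=O)OC1 | starting material
2 | (4S)-4-methyloxolan-2-one | C[C@@H]1COC(=O)C1 | intermediate
3 | allyl bromide (3-bromoprop-1-ene) | C=CCBr | starting material
4 | (3S,4S)-4-methyl-3-(prop-2-en-1-yl)oxolan-2-one (allyl trans to methyl) | C=CC[C@@H]1C(=O)OC[C@H]1C | intermediate
5 | (3R,4S)-3-(hydroxymethyl)-4-methyl-3-(prop-2-en-1-yl)oxolan-2-one (hydroxymethyl trans to methyl) | C=CC[C@@]1(CO)C(=O)OC[C@H]1C | intermediate
6 | (3R,4S)-3-{[tert-butyl(diphenyl)silyl]oxymethyl}-4-methyl-3-(prop-2-en-1-yl)oxolan-2-one | C=CC[C@@]1(CO[Si](c2ccccc2)(c2ccccc2)C(C)(C)C)C(=O)OC[C@H]1C | intermediate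
7 | (3R,4S)-3-{[tert-butyl(diphenyl)silyl]oxymethyl}-4-methyl-3-(prop-2-en-1-yl)oxolan-2-ol (both anomers) | C=CC[C@@]1(CO[Si](c2ccccc2)(c2ccccc2)C(C)(C)C)C(O)OC[C@H]1C | intermediate
8 | (2S,3R)-3-{[tert-butyl(diphenyl)silyl]oxymethyl}-3-(1,3-dithian-2-yl)-2-methylhex-5-en-1-ol | C=CC[C@@](CO[Si](c1ccccc1)(c1ccccc1)C(C)(C)C)(C1SCCCS1)[C@H](C)CO | intermediate
9 | (2S,3R)-3-{[tert-butyl(diphenyl)silyl]oxymethyl}-3-(1,3-dithian-2-yl)-2-methylhex-5-enal | C=CC[C@@](CO[Si](c1ccccc1)(c1ccccc1)C(C)(C)C)(C1SCCCS1)[C@H](C)C=O | intermediate (not isolated)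
10 | methyl (2E,4R,5R)-5-{[tert-butyl(diphenyl)silyl]oxymethyl}-5-(1,3-dithian-2-yl)-4-methylocta-2,7-dienoate | C=CC[C@@](CO[Si](c1ccccc1)(c1ccccc1)C(C)(C)C)(C1SCCCS1)[C@H](C)/C=C/C(=O)OC | intermediate
11 | (3,4-dimethoxyphenyl)boronic acid | OB(O)c1ccc(OC)c(OC)c1 | starting material
12 | methyl (3S,4R,5R)-5-{[tert-butyl(diphenyl)silyl]oxymethyl}-3-(3,4-dimethoxyphenyl)-5-(1,3-dithian-2-yl)-4-methyloct-7-enoate | C=CC[C@@](CO[Si](c1ccccc1)(c1ccccc1)C(C)(C)C)(C1SCCCS1)[C@H](C)[C@H](CC(=O)OC)c1ccc(OC)c(OC)c1 | intermediate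
13 | methyl (2RS,3S,4R,5R)-5-{[tert-butyl(diphenyl)silyl]oxymethyl}-3-(3,4-dimethoxyphenyl)-5-(1,3-dithian-2-yl)-2-hydroxy-4-methyloct-7-enoate | C=CC[C@@](CO[Si](c1ccccc1)(c1ccccc1)C(C)(C)C)(C1SCCCS1)[C@H](C)[C@H](C(O)C(=O)OC)c1ccc(OC)c(OC)c1 | intermediate
14 | methyl (2RS,3S,4R,5R)-5-{[tert-butyl(diphenyl)silyl]oxymethyl}-3-(3,4-dimethoxyphenyl)-5-(1,3-dithian-2-yl)-2-methoxy-4-methyloct-7-enoate | C=CC[C@@](CO[Si](c1ccccc1)(c1ccccc1)C(C)(C)C)(C1SCCCS1)[C@H](C)[C@H](C(OC)C(=O)OC)c1ccc(OC)c(OC)c1 | intermediate
15 | diethyl (methoxymethyl)phosphonate | CCOP(=O)(COC)OCC | starting material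
16 | diethyl [(1RS,3RS,4S,5R,6R)-6-{[tert-butyl(diphenyl)silyl]oxymethyl}-4-(3,4-dimethoxyphenyl)-6-(1,3-dithian-2-yl)-1,3-dimethoxy-5-methyl-2-oxonon-8-en-1-yl]phosphonate | C=CC[C@@](CO[Si](c1ccccc1)(c1ccccc1)C(C)(C)C)(C1SCCCS1)[C@H](C)[C@H](C(OC)C(=O)C(OC)P(=O)(OCC)OCC)c1ccc(OC)c(OC)c1 | intermediate
17 | diethyl [(1RS,3RS,4S,5R,6R)-6-{[tert-butyl(diphenyl)silyl]oxymethyl}-4-(3,4-dimethoxyphenyl)-6-formyl-1,3-dimethoxy-5-methyl-2-oxonon-8-en-1-yl]phosphonate | C=CC[C@@](CO[Si](c1ccccc1)(c1ccccc1)C(C)(C)C)(C=O)[C@H](C)[C@H](C(OC)C(=O)C(OC)P(=O)(OCC)OCC)c1ccc(OC)c(OC)c1 | intermediate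
18 | (4S,5R,6S,7RS)-4-{[tert-butyl(diphenyl)silyl]oxymethyl}-6-(3,4-dimethoxyphenyl)-2,7-dimethoxy-5-methyl-4-(prop-2-en-1-yl)cyclohept-2-en-1-one | C=CC[C@@]1(CO[Si](c2ccccc2)(c2ccccc2)C(C)(C)C)C=C(OC)C(=O)C(OC)[C@H](c2ccc(OC)c(OC)c2)[C@H]1C | intermediate
19 | (4S,5R,6S,7RS)-6-(3,4-dimethoxyphenyl)-4-(hydroxymethyl)-2,7-dimethoxy-5-methyl-4-(prop-2-en-1-yl)cyclohept-2-en-1-one | C=CC[C@@]1(CO)C=C(OC)C(=O)C(OC)[C@H](c2ccc(OC)c(OC)c2)[C@H]1C | intermediate
20 | (1S,2R,3S,4RS)-3-(3,4-dimethoxyphenyl)-4,6-dimethoxy-2-methyl-5-oxo-1-(prop-2-en-1-yl)cyclohept-6-ene-1-carbaldehyde (formyl trans to methyl, aryl trans to methyl) | C=CC[C@@]1(C=O)C=C(OC)C(=O)C(OC)[C@H](c2ccc(OC)c(OC)c2)[C@H]1C | intermediate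
21 | lithium (1R,5S,6R,7S,8R)-7-(3,4-dimethoxyphenyl)-1,3-dimethoxy-6-methyl-2-oxo-5-(prop-2-en-1-yl)bicyclo[3.2.1]oct-3-en-8-olate (C8 oxygen over the C2–C4 bridge) | C=CC[C@]12C=C(OC)C(=O)[C@](OC)([C@@H]1O[Li])[C@H](c1ccc(OC)c(OC)c1)[C@H]2C | intermediate (not isolated)
22 | (1R,5S,6R,7S,8R)-7-(3,4-dimethoxyphenyl)-1,3-dimethoxy-6-methyl-5-(prop-2-en-1-yl)-8-[(triethylsilyl)oxy]bicyclo[3.2.1]oct-3-en-2-one | C=CC[C@]12C=C(OC)C(=O)[C@](OC)([C@@H]1O[Si](CC)(CC)CC)[C@H](c1ccc(OC)c(OC)c1)[C@H]2C | intermediate
23 | (1S,2S,5S,6R,7S,8R)-7-(3,4-dimethoxyphenyl)-1,3-dimethoxy-6-methyl-5-(prop-2-en-1-yl)-8-[(triethylsilyl)oxy]bicyclo[3.2.1]oct-3-en-2-ol | C=CC[C@]12C=C(OC)[C@H](O)[C@](OC)([C@@H]1O[Si](CC)(CC)CC)[C@H](c1ccc(OC)c(OC)c1)[C@H]2C | intermediate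
24 | (1S,2S,5S,6R,7S,8R)-7-(3,4-dimethoxyphenyl)-1,3-dimethoxy-6-methyl-5-(prop-2-en-1-yl)-8-[(triethylsilyl)oxy]bicyclo[3.2.1]oct-3-en-2-yl acetate | C=CC[C@]12C=C(OC)[C@H](OC(C)=O)[C@](OC)([C@@H]1O[Si](CC)(CC)CC)[C@H](c1ccc(OC)c(OC)c1)[C@H]2C | intermediate
25 | (1R,2S,5S,6R,7S,8R)-7-(3,4-dimethoxyphenyl)-8-hydroxy-1,3-dimethoxy-6-methyl-5-(prop-2-en-1-yl)bicyclo[3.2.1]oct-3-en-2-yl acetate | C=CC[C@]12C=C(OC)[C@H](OC(C)=O)[C@](OC)([C@@H]1O)[C@H](c1ccc(OC)c(OC)c1)[C@H]2C | intermediate
26 | (1S,2S,5S,6R,7S)-7-(3,4-dimethoxyphenyl)-1,3-dimethoxy-6-methyl-8-oxo-5-(prop-2-en-1-yl)bicyclo[3.2.1]oct-3-en-2-yl acetate | C=CC[C@]12C=C(OC)[C@H](OC(C)=O)[C@](OC)(C1=O)[C@H](c1ccc(OC)c(OC)c1)[C@H]2C | target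

## Step count and least certain steps

Total: 20 steps. Longest linear sequence: 20 steps (1 to 26); compounds 3, 11 and 15 are purchased and enter in steps 2, 8 and 11.

**Step 16 (key step).** The most likely failures are reversal of the aldol addition before the aldolate is silylated, and attack of the amide base on the aldehyde instead of proton removal at the hindered C1. A loose, non-bridged transition state would also erode the C8 selectivity on which step 17 depends. Fallback: from 20 the closure is run as an acid-mediated Mukaiyama aldol. Et3SiOTf and i-Pr2NEt in CH2Cl2 at −78 °C convert the ketone, in the presence of the aldehyde, into the triethylsilyl dienol ether (1S,2R,3S)-3-(3,4-dimethoxyphenyl)-4,6-dimethoxy-2-methyl-1-(prop-2-en-1-yl)-5-[(triethylsilyl)oxy]cyclohepta-4,6-diene-1-carbaldehyde F1. The same silyl triflate activates the aldehyde, and bond formation with silyl transfer leads directly to 22, where the route is rejoined. No strong base and no free aldolate are involved.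

**Step 8.** Aryl transfer may be slow or poorly selective for three reasons: the dithiane sulfur atoms can occupy the rhodium, the β-carbon is screened by the neighbouring quaternary centre, and the catalyst may work against the bias of C6. Fallback: from 8, oxidation as in step 7 and Horner–Wadsworth–Emmons olefination with diethyl {2-oxo-2-[(4S)-2-oxo-4-phenyl-1,3-oxazolidin-3-yl]ethyl}phosphonate (LiCl, i-Pr2NEt) give the imide (4S)-3-[(2E,4R,5R)-5-{[tert-butyl(diphenyl)silyl]oxymethyl}-5-(1,3-dithian-2-yl)-4-methylocta-2,7-dienoyl]-4-phenyl-1,3-oxazolidin-2-one F2. (3,4-Dimethoxyphenyl)magnesium bromide with CuBr·SMe2 in THF at −20 °C adds the aryl group anti to the auxiliary phenyl group in the chelated s-cis conformer and gives (4S)-3-[(3S,4R,5R)-5-{[tert-butyl(diphenyl)silyl]oxymethyl}-3-(3,4-dimethoxyphenyl)-5-(1,3-dithian-2-yl)-4-methyloct-7-enoyl]-4-phenyl-1,3-oxazolidin-2-one F3. NaOMe in MeOH releases the auxiliary and returns 12. Copper is indifferent to the thioacetal and the sense of addition rests on the auxiliary alone.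

**Step 13.** Ring closure may be too slow against intermolecular olefination, or against aldol attack of a C1 enolate on the aldehyde, because a hindered α-methoxy phosphonate anion must reach a neopentyl aldehyde through a seven-membered transition state. Fallback (ring-closing metathesis at the same bond), from 14:
- MeI and CaCO3 in aqueous MeCN give methyl (2RS,3S,4R,5R)-5-{[tert-butyl(diphenyl)silyl]oxymethyl}-3-(3,4-dimethoxyphenyl)-5-formyl-2-methoxy-4-methyloct-7-enoate F4.
- Ph3P=CH2 gives methyl (2RS,3S,4R,5R)-5-{[tert-butyl(diphenyl)silyl]oxymethyl}-3-(3,4-dimethoxyphenyl)-5-ethenyl-2-methoxy-4-methyloct-7-enoate F5.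
- MeNHOMe·HCl and i-PrMgCl give the amide (2RS,3S,4R,5R)-5-{[tert-butyl(diphenyl)silyl]oxymethyl}-3-(3,4-dimethoxyphenyl)-5-ethenyl-N,2-dimethoxy-N,4-dimethyloct-7-enamide F6.
- 1-Methoxyvinyllithium gives (4RS,5S,6R,7R)-7-{[tert-butyl(diphenyl)silyl]oxymethyl}-5-(3,4-dimethoxyphenyl)-7-ethenyl-2,4-dimethoxy-6-methyldeca-1,9-dien-3-one F7.
- The second-generation Grubbs catalyst in dilute toluene closes the seven-membered ring between the C5 vinyl group and the methoxyvinyl ketone and returns 18.

The allyl group can only give an eight-membered ring and should lose to the seven-membered closure, but that competition is why metathesis is the reserve and not the first choice.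

**Step 17.** Both faces of C2 are hindered (the silyloxy group above, the C1–C7 bond below), so the reduction may be sluggish, and forcing it risks loss of the silyl group and hydride delivery to the wrong face. Fallback, from 22: HF·pyridine gives the free ketol (1R,5S,6R,7S,8R)-7-(3,4-dimethoxyphenyl)-8-hydroxy-1,3-dimethoxy-6-methyl-5-(prop-2-en-1-yl)bicyclo[3.2.1]oct-3-en-2-one F8. Me4NBH(OAc)3 in MeCN–AcOH then delivers hydride from the C8 oxygen to the C8-side face on purpose and gives the diol (1R,2R,5S,6R,7S,8R)-7-(3,4-dimethoxyphenyl)-1,3-dimethoxy-6-methyl-5-(prop-2-en-1-yl)bicyclo[3.2.1]oct-3-ene-2,8-diol F9, with the C2 hydroxyl on the C6–C7 side. A Mitsunobu reaction with acetic acid (PPh3, diisopropyl azodicarboxylate) inverts C2 and installs the acetate in one operation. The bridge carbinol cannot be displaced from the rear, so the product is 25, where the route is rejoined. The displacement at C2 is itself hindered, which is why this is the reserve.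

## Further compounds

F1 | step 16 | (1S,2R,3S)-3-(3,4-dimethoxyphenyl)-4,6-dimethoxy-2-methyl-1-(prop-2-en-1-yl)-5-[(triethylsilyl)oxy]cyclohepta-4,6-diene-1-carbaldehyde | C=CC[C@@]1(C=O)C=C(OC)C(O[Si](CC)(CC)CC)=C(OC)[C@H](c2ccc(OC)c(OC)c2)[C@H]1C
F2 | step 8 | (4S)-3-[(2E,4R,5R)-5-{[tert-butyl(diphenyl)silyl]oxymethyl}-5-(1,3-dithian-2-yl)-4-methylocta-2,7-dienoyl]-4-phenyl-1,3-oxazolidin-2-one | C=CC[C@@](CO[Si](c1ccccc1)(c1ccccc1)C(C)(C)C)(C1SCCCS1)[C@H](C)/C=C/C(=O)N1C(=O)OC[C@@H]1c1ccccc1
F3 | step 8 | (4S)-3-[(3S,4R,5R)-5-{[tert-butyl(diphenyl)silyl]oxymethyl}-3-(3,4-dimethoxyphenyl)-5-(1,3-dithian-2-yl)-4-methyloct-7-enoyl]-4-phenyl-1,3-oxazolidin-2-one | C=CC[C@@](CO[Si](c1ccccc1)(c1ccccc1)C(C)(C)C)(C1SCCCS1)[C@H](C)[C@H](CC(=O)N1C(=O)OC[C@@H]1c1ccccc1)c1ccc(OC)c(OC)c1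
F4 | step 13 | methyl (2RS,3S,4R,5R)-5-{[tert-butyl(diphenyl)silyl]oxymethyl}-3-(3,4-dimethoxyphenyl)-5-formyl-2-methoxy-4-methyloct-7-enoate | C=CC[C@@](CO[Si](c1ccccc1)(c1ccccc1)C(C)(C)C)(C=O)[C@H](C)[C@H](C(OC)C(=O)OC)c1ccc(OC)c(OC)c1
F5 | step 13 | methyl (2RS,3S,4R,5R)-5-{[tert-butyl(diphenyl)silyl]oxymethyl}-3-(3,4-dimethoxyphenyl)-5-ethenyl-2-methoxy-4-methyloct-7-enoate | C=CC[C@@](CO[Si](c1ccccc1)(c1ccccc1)C(C)(C)C)(C=C)[C@H](C)[C@H](C(OC)C(=O)OC)c1ccc(OC)c(OC)c1
F6 | step 13 | (2RS,3S,4R,5R)-5-{[tert-butyl(diphenyl)silyl]oxymethyl}-3-(3,4-dimethoxyphenyl)-5-ethenyl-N,2-dimethoxy-N,4-dimethyloct-7-enamide | C=CC[C@@](CO[Si](c1ccccc1)(c1ccccc1)C(C)(C)C)(C=C)[C@H](C)[C@H](C(OC)C(=O)N(C)OC)c1ccc(OC)c(OC)c1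
F7 | step 13 | (4RS,5S,6R,7R)-7-{[tert-butyl(diphenyl)silyl]oxymethyl}-5-(3,4-dimethoxyphenyl)-7-ethenyl-2,4-dimethoxy-6-methyldeca-1,9-dien-3-one | C=CC[C@@](CO[Si](c1ccccc1)(c1ccccc1)C(C)(C)C)(C=C)[C@H](C)[C@H](C(OC)C(=O)C(=C)OC)c1ccc(OC)c(OC)c1
F8 | step 17 | (1R,5S,6R,7S,8R)-7-(3,4-dimethoxyphenyl)-8-hydroxy-1,3-dimethoxy-6-methyl-5-(prop-2-en-1-yl)bicyclo[3.2.1]oct-3-en-2-one | C=CC[C@]12C=C(OC)C(=O)[C@](OC)([C@@H]1O)[C@H](c1ccc(OC)c(OC)c1)[C@H]2C
F9 | step 17 | (1R,2R,5S,6R,7S,8R)-7-(3,4-dimethoxyphenyl)-1,3-dimethoxy-6-methyl-5-(prop-2-en-1-yl)bicyclo[3.2.1]oct-3-ene-2,8-diol | C=CC[C@]12C=C(OC)[C@@H](O)[C@](OC)([C@@H]1O)[C@H](c1ccc(OC)c(OC)c1)[C@H]2C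
A1 | alternative 1 | 2-allyl-4-(3,4-dimethoxyphenyl)-5-methoxy-3-methylcyclopentan-1-one (aryl trans to methyl) | C=CCC1C(=O)C(OC)[C@H](c2ccc(OC)c(OC)c2)[C@H]1C
A2 | alternative 1 | (1Z,4E)-1-(3,4-dimethoxyphenyl)-2-methoxy-4-(prop-2-en-1-yl)hexa-1,4-dien-3-one | COc1ccc(/C=C(OC)/C(=O)/C(CC=C)=C/C)cc1OC
A3 | alternative 2 | 2-acetoxy-5-allyl-7-(3,4-dimethoxyphenyl)-1-methoxy-6-methylbicyclo[3.2.1]octane-3,8-dione | C=CC[C@]12CC(=O)[C@H](OC(C)=O)[C@](OC)(C1=O)[C@H](c1ccc(OC)c(OC)c1)[C@H]2C
A4 | alternative 2 | 1,3-dioxoisoindolin-2-yl 3-[6-acetoxy-1-methoxy-2,5-dioxo-3-(prop-2-en-1-yl)cyclohex-3-en-1-yl]-3-(3,4-dimethoxyphenyl)-2-methylpropanoate | C=CCC1=CC(=O)[C@H](OC(C)=O)[C@](OC)(C1=O)[C@H](c1ccc(OC)c(OC)c1)C(C)C(=O)ON1C(=O)c2ccccc2C1=O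
A5 | alternative 3 | 5-allyl-2-(tert-butyldimethylsilyloxy)-7-(3,4-dimethoxyphenyl)-1,3-dimethoxy-6-methylbicyclo[3.2.1]oct-3-en-8-one | C=CC[C@]12C=C(OC)[C@H](O[Si](C)(C)C(C)(C)C)[C@](OC)(C1=O)[C@H](c1ccc(OC)c(OC)c1)[C@H]2C
A6 | alternative 3 | 5-allyl-2-[(E)-3-bromo-1-(tert-butyldimethylsilyloxy)-2-methoxyprop-2-en-1-yl]-3-(3,4-dimethoxyphenyl)-2-methoxy-4-methylcyclopentan-1-one | C=CCC1C(=O)[C@@](OC)([C@@H](O[Si](C)(C)C(C)(C)C)/C(OC)=C\Br)[C@H](c2ccc(OC)c(OC)c2)[C@H]1C
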